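**Strategy.** The diarylpropane is cut at the ring A aryl–CH2 bond (B-alkyl Suzuki coupling of a ring B allyl group with a ring A iodide). Ring B rests on one idea: its dihydrofuran ring (O1, C2, C3, C3a, C7a) with the C2 stereocentre and the CMe2OH group is a 1,2-oxygen-shifted 2,2-dimethylchroman-3-ol. Activating that carbinol lets the pyran oxygen, antiperiplanar to the C–O bond, move from the CMe2 carbon to the carbinol carbon with inversion while water takes the tertiary carbon; one operation contracts the six-membered ring, sets C2 as R and creates the tertiary alcohol. The precursor, (S)-6-allyl-8-methoxy-2,2-dimethylchroman-3-ol, comes from eugenol by chromenylation, Jacobsen epoxidation and hydride opening.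

Key step: step 4

Assumption: the (S,S)-salen manganese catalyst is taken to give the (3S,4S)-epoxide of a 2,2-dimethyl-2H-chromene, the usual sense for this substrate class; were the sense opposite, the (R,R)-catalyst would be used.

**Step 1**
Reactants: 1 eugenol (4-allyl-2-methoxyphenol); 2 3-methylbut-2-enal
Product: 3 6-allyl-8-methoxy-2,2-dimethyl-2H-chromene
Conditions: PhB(OH)2 (1 equiv), AcOH, toluene, reflux, Dean–Stark
Reagents that add atoms: 3-methylbut-2-enal, CC(C)=CC=O
Why: Boronic-acid-templated ortho-condensation of a phenol with an enal followed by oxa-6π ring closure (chromenylation) should give a single chromene, because C6 is the only free ortho position of 1.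

**Step 2**
Reactants: 3
Product: 4 (1aS,7bS)-6-allyl-4-methoxy-2,2-dimethyl-1a,7b-dihydro-2H-oxireno[2,3-c]chromene (the 3S,4S epoxide in chromane numbering)
Conditions: (S,S)-N,N'-bis(3,5-di-tert-butylsalicylidene)cyclohexane-1,2-diaminomanganese chloride (trivalent manganese, cat.), aq. NaOCl (pH 11.3), 4-phenylpyridine N-oxide, CH2Cl2, 0 °C
Reagents that add atoms: sodium hypochlorite, [Na+].[O-]Cl
Why: Jacobsen–Katsuki epoxidation, for which cis-disubstituted aryl-conjugated 2,2-dimethylchromenes are the best substrate class, should set both epoxide carbons as S under control of the (S,S)-salen ligand, while the isolated monosubstituted allyl alkene is a poor substrate and should stay untouched.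

**Step 3**
Reactants: 4
Product: 5 (3S)-6-allyl-8-methoxy-2,2-dimethyl-3,4-dihydro-2H-chromen-3-ol
Conditions: LiAlH4, THF, 0 °C
Reagents that add atoms: none
Why: Hydride should open the epoxide by SN2 attack at the benzylic C4 rather than at the neopentyl C3, so the C3–O bond and its S configuration are carried over unchanged.

**Step 4**
Reactants: 5
Product: 8 2-[(2R)-5-allyl-7-methoxy-2,3-dihydro-1-benzofuran-2-yl]propan-2-ol, via chroman-3-yl triflate 6 (not isolated), via bridged oxiranium triflate 7 (not isolated)
Conditions: Tf2O, 2,6-di-tert-butyl-4-methylpyridine (DTBMP), CH2Cl2, −78 °C; then (CF3)2CHOH/H2O (4:1), −40 °C to rt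
Reagents that add atoms: water, O
Why: The carbinol is triflated to 6, and in the half-chair with a pseudo-equatorial C3–OTf the O1–C2 bond lies antiperiplanar to the leaving group, so the ring oxygen should displace triflate from the back to give the aryl-bridged oxiranium ion 7, which water opens at the tertiary carbon; the six-membered pyran thereby becomes the five-membered dihydrofuran carrying CMe2OH. The closest known reaction types are the ring contraction of 2,2-dimethylchroman-3-ols on activation of the hydroxyl group (deoxyfluorinating reagents, sulfonates) and the ring-oxygen-assisted contraction of pyranose 2-triflates to 2,5-anhydro sugars. The O1–C3 bond formation is at once a 3-exo-tet closure (oxiranium ring) and a 5-exo-tet closure (dihydrofuran ring), and the later opening at the CMe2 carbon leaves only the five-membered ring. The new stereocentre (C2 of the dihydrobenzofuran) is the former carbinol carbon, inverted once by the intramolecular back-side attack, so (3S)-5 should give (2R)-8 stereospecifically with the enantiopurity set in step 2. The step needs the 1,2-oxygen shift to win over E2 loss of a benzylic C4 proton (back to 3), over a methyl shift from C2 and over proton loss from the bridged ion; lone-pair participation in an ionising, weakly nucleophilic medium, a hindered pyridine that is a poor E2 base, low temperature and a large excess of water as trap are meant to secure this. Opening of 7 by water at the secondary carbon would only return 5, which can be recycled.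

**Step 5**
Reactants: 8
Product: 9 2-[(2R)-5-allyl-4-iodo-7-methoxy-2,3-dihydro-1-benzofuran-2-yl]propan-2-ol
Conditions: NIS, TFA (cat.), MeCN, 0 °C to rt, dark
Reagents that add atoms: N-iodosuccinimide, O=C1CCC(=O)N1I
Why: Electrophilic aromatic iodination should go to C4, para to the methoxy group, because the positions ortho and para to O1 are all substituted and the methoxy methyl, turned away from O1, shields the only other open site C6; the activated arene should react faster than the terminal alkene.

**Step 6**
Reactants: 9; 10 tributyl(3-methylbut-2-en-1-yl)stannane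
Product: 11 2-[(2R)-5-allyl-7-methoxy-4-(3-methylbut-2-en-1-yl)-2,3-dihydro-1-benzofuran-2-yl]propan-2-ol
Conditions: Pd(PPh3)4 (cat.), CsF, DMF, 80 °C
Reagents that add atoms: tributyl(3-methylbut-2-en-1-yl)stannane, CCCC[Sn](CCCC)(CCCC)CC=C(C)C
Why: Stille coupling of the hindered aryl iodide should give the linear prenyl arene, since the aryl(allyl)palladium intermediate eliminates reductively at the unsubstituted allyl terminus, and the free tertiary alcohol is tolerated.

**Step 7**
Reactants: 12 resorcinol; 13 1-bromo-3-methylbut-2-ene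
Product: 14 3-[(3-methylbut-2-en-1-yl)oxy]phenol
Conditions: K2CO3, acetone, reflux, threefold excess of 12
Reagents that add atoms: 1-bromo-3-methylbut-2-ene, CC(C)=CCBr
Why: Williamson mono-etherification, with the diol in excess to suppress the bis-ether.

**Step 8**
Reactants: 14
Product: 15 4-(2-methylbut-3-en-2-yl)benzene-1,3-diol
Conditions: N,N-diethylaniline, 190 °C
Reagents that add atoms: none
Why: Aromatic Claisen rearrangement ([3,3]) turns the prenyl ether into the ortho 1,1-dimethylallyl phenol, and the bulky migrating terminus should prefer C6 (para to the free hydroxyl) over C2 between the two oxygens, the basic solvent holding back acid-catalysed cyclisation of the product.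

**Step 9**
Reactants: 15
Product: 16 4-iodo-6-(2-methylbut-3-en-2-yl)benzene-1,3-diol
Conditions: NIS (1.0 equiv), MeCN, −30 °C
Reagents that add atoms: N-iodosuccinimide, O=C1CCC(=O)N1I
Why: Electrophilic iodination of a 4-alkylresorcinol should take place at C6 (para to one hydroxyl, ortho to the other), which is more accessible than C2, and far faster than any reaction at the hindered vinyl group.

**Step 10**
Reactants: 16
Product: 17 4-iodo-6-(2-methylbut-3-en-2-yl)-1,3-phenylene bis(2,2-dimethylpropanoate)
Conditions: pivaloyl chloride, Et3N, DMAP (cat.), CH2Cl2, 0 °C to rt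
Reagents that add atoms: pivaloyl chloride, CC(C)(C)C(=O)Cl
Why: Double O-acylation stabilises the iodoresorcinol, makes the aryl iodide less electron-rich for oxidative addition, and gives esters that survive aqueous phosphate but fall to thiolate in the last step.

**Step 11**
Reactants: 11; 17
Product: 19 4-{3-[(2R)-2-(2-hydroxypropan-2-yl)-7-methoxy-4-(3-methylbut-2-en-1-yl)-2,3-dihydro-1-benzofuran-5-yl]propyl}-6-(2-methylbut-3-en-2-yl)-1,3-phenylene bis(2,2-dimethylpropanoate), via B-alkyl-9-BBN 18 (not isolated)
Conditions: 9-BBN (1.5 equiv), THF, 0 °C to rt; then aq. K3PO4, 17, PdCl2(dppf) (cat.), DMF, 50 °C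
Reagents that add atoms: none
Why: 9-BBN should add anti-Markovnikov to the monosubstituted allyl alkene far faster than to the trisubstituted prenyl alkene, and the B-alkyl Suzuki–Miyaura coupling then joins the primary alkylborane to the aryl iodide, excess B–H being quenched by the aqueous base before 17 with its vinyl group is added.

**Step 12**
Reactants: 19
Product: 20 4-{3-[(2R)-7-hydroxy-2-(2-hydroxypropan-2-yl)-4-(3-methylbut-2-en-1-yl)-2,3-dihydro-1-benzofuran-5-yl]propyl}-6-(2-methylbut-3-en-2-yl)benzene-1,3-diol
Conditions: NaSEt (excess), DMF, 120 °C, degassed; aq. NH4Cl work-up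
Reagents that add atoms: none
Why: Ethanethiolate should cleave both aryl pivalates by acyl transfer and the aryl methyl ether by SN2 attack at methyl, under non-acidic conditions that leave the tertiary alcohol, the prenyl and 1,1-dimethylallyl groups and the C2 stereocentre untouched.

**Compound list**
1 | eugenol (4-allyl-2-methoxyphenol) | C=CCc1ccc(O)c(OC)c1 | starting material
2 | 3-methylbut-2-enal | CC(C)=CC=O | starting material
3 | 6-allyl-8-methoxy-2,2-dimethyl-2H-chromene | C=CCc1cc(OC)c2OC(C)(C)C=Cc2c1 | intermediate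
4 | (1aS,7bS)-6-allyl-4-methoxy-2,2-dimethyl-1a,7b-dihydro-2H-oxireno[2,3-c]chromene | C=CCc1cc(OC)c2OC(C)(C)[C@H]3O[C@H]3c2c1 | intermediate
5 | (3S)-6-allyl-8-methoxy-2,2-dimethyl-3,4-dihydro-2H-chromen-3-ol | C=CCc1cc(OC)c2OC(C)(C)[C@@H](O)Cc2c1 | intermediate
6 | (3S)-6-allyl-8-methoxy-2,2-dimethyl-3,4-dihydro-2H-chromen-3-yl trifluoromethanesulfonate | C=CCc1cc(OC)c2OC(C)(C)[C@@H](OS(=O)(=O)C(F)(F)F)Cc2c1 | intermediate (not isolated)
7 | bridged oxiranium triflate (ring oxygen bonded to the aryl carbon, to the inverted former C3 and to the CMe2 carbon) | C=CCc1cc(OC)c2[O+]3[C@H](Cc2c1)C3(C)C.[O-]S(=O)(=O)C(F)(F)F | intermediate (not isolated)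
8 | 2-[(2R)-5-allyl-7-methoxy-2,3-dihydro-1-benzofuran-2-yl]propan-2-ol | C=CCc1cc(OC)c2O[C@@H](C(C)(C)O)Cc2c1 | intermediate
9 | 2-[(2R)-5-allyl-4-iodo-7-methoxy-2,3-dihydro-1-benzofuran-2-yl]propan-2-ol | C=CCc1cc(OC)c2O[C@@H](C(C)(C)O)Cc2c1I | intermediate
10 | tributyl(3-methylbut-2-en-1-yl)stannane | CCCC[Sn](CCCC)(CCCC)CC=C(C)C | starting material
11 | 2-[(2R)-5-allyl-7-methoxy-4-(3-methylbut-2-en-1-yl)-2,3-dihydro-1-benzofuran-2-yl]propan-2-ol | C=CCc1cc(OC)c2O[C@@H](C(C)(C)O)Cc2c1CC=C(C)C | intermediate
12 | resorcinol | Oc1cccc(O)c1 | starting material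
13 | 1-bromo-3-methylbut-2-ene | CC(C)=CCBr | starting material
14 | 3-[(3-methylbut-2-en-1-yl)oxy]phenol | CC(C)=CCOc1cccc(O)c1 | intermediate
15 | 4-(2-methylbut-3-en-2-yl)benzene-1,3-diol | C=CC(C)(C)c1ccc(O)cc1O | intermediate
16 | 4-iodo-6-(2-methylbut-3-en-2-yl)benzene-1,3-diol | C=CC(C)(C)c1cc(I)c(O)cc1O | intermediate
17 | 4-iodo-6-(2-methylbut-3-en-2-yl)-1,3-phenylene bis(2,2-dimethylpropanoate) | C=CC(C)(C)c1cc(I)c(OC(=O)C(C)(C)C)cc1OC(=O)C(C)(C)C | intermediate
18 | 9-{3-[(2R)-2-(2-hydroxypropan-2-yl)-7-methoxy-4-(3-methylbut-2-en-1-yl)-2,3-dihydro-1-benzofuran-5-yl]propyl}-9-borabicyclo[3.3.1]nonane | C(CCc1cc(OC)c2O[C@@H](C(C)(C)O)Cc2c1CC=C(C)C)B1C2CCCC1CCC2 | intermediate (not isolated)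
19 | 4-{3-[(2R)-2-(2-hydroxypropan-2-yl)-7-methoxy-4-(3-methylbut-2-en-1-yl)-2,3-dihydro-1-benzofuran-5-yl]propyl}-6-(2-methylbut-3-en-2-yl)-1,3-phenylene bis(2,2-dimethylpropanoate) | C=CC(C)(C)c1cc(CCCc2cc(OC)c3O[C@@H](C(C)(C)O)Cc3c2CC=C(C)C)c(OC(=O)C(C)(C)C)cc1OC(=O)C(C)(C)C | intermediate
20 | 4-{3-[(2R)-7-hydroxy-2-(2-hydroxypropan-2-yl)-4-(3-methylbut-2-en-1-yl)-2,3-dihydro-1-benzofuran-5-yl]propyl}-6-(2-methylbut-3-en-2-yl)benzene-1,3-diol | C=CC(C)(C)c1cc(CCCc2cc(O)c3c(c2CC=C(C)C)C[C@H](C(C)(C)O)O3)c(O)cc1O | target

**Step count.** Total: 12 steps. Longest linear sequence: 8 steps (steps 1–6, 11, 12); ring A iodide 17 is made in 4 steps (steps 7–10).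

**Steps most likely to fail**

1. Step 4 (ring contraction). After ionisation, the bridged ion may lose a proton before water reaches the tertiary carbon, or the triflate may eliminate toward the benzylic position; in the second case chromene 3 is recovered and recycled. The fallback sets out from 5 and comes back at 8. The contraction is run on purpose as a dehydration (Tf2O, DTBMP, CH2Cl2, −78 °C to rt, no water), which should give (2R)-5-allyl-7-methoxy-2-(prop-1-en-2-yl)-2,3-dihydro-1-benzofuran F1. Its 1,1-disubstituted alkene should be epoxidised in preference to the monosubstituted allyl group (mCPBA, one equivalent, NaHCO3, CH2Cl2, 0 °C) to give (2R)-5-allyl-7-methoxy-2-(2-methyloxiran-2-yl)-2,3-dihydro-1-benzofuran F2; both epimers at the oxirane carbon serve, because that centre is lost. LiAlH4 in THF should then open F2 at its CH2 terminus to give 8.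

2. Step 5 (iodination). The iodonium may attack C6 or the allyl double bond in competition with C4. The fallback sets out from 8 and comes back at 20, using the free phenol as a stronger para director.
   - NaSEt in DMF at 120 °C demethylates 8 to (2R)-5-allyl-2-(2-hydroxypropan-2-yl)-2,3-dihydro-1-benzofuran-7-ol F3.
   - Tetrabutylammonium tribromide in CH2Cl2/MeOH at 0 °C, a bulky para-selective brominating agent for phenols, should give the 4-bromo phenol F4.
   - Stille coupling with 10 (Pd2(dba)3, P(t-Bu)3, CsF, dioxane, 90 °C) should give the 4-prenyl phenol F5.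
   - Hydroboration with 9-BBN (one extra equivalent for the phenol) gives the B-alkyl-9-BBN F6, which is coupled with 17 as in step 11 to the bis-pivalate F7.
   - K2CO3 in MeOH removes the pivalates to give 20.

3. Step 8 (Claisen rearrangement). The allyl unit may migrate to C2 between the oxygens, the ether may cleave, or the product phenol may cyclise onto its new vinyl group at 190 °C. The fallback sets out from 14 and comes back at 17, blocking C2 with a bulky ester and using the single free phenol to direct the iodination.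
   - Pivaloyl chloride, Et3N and DMAP convert 14 into 3-[(3-methylbut-2-en-1-yl)oxy]phenyl 2,2-dimethylpropanoate F8.
   - Rearrangement (N,N-diethylaniline, 180 °C) should then go only to the open ortho position to give 3-hydroxy-4-(2-methylbut-3-en-2-yl)phenyl 2,2-dimethylpropanoate F9.
   - NIS in MeCN iodinates para to the free hydroxyl to give 5-hydroxy-2-iodo-4-(2-methylbut-3-en-2-yl)phenyl 2,2-dimethylpropanoate F10.
   - A second pivaloylation gives 17.

**Further compounds**
F1 | step 4 | (2R)-5-allyl-7-methoxy-2-(prop-1-en-2-yl)-2,3-dihydro-1-benzofuran | C=CCc1cc(OC)c2O[C@@H](C(C)=C)Cc2c1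
F2 | step 4 | (2R)-5-allyl-7-methoxy-2-(2-methyloxiran-2-yl)-2,3-dihydro-1-benzofuran (both epimers at the oxirane carbon) | C=CCc1cc(OC)c2O[C@@H](C3(C)CO3)Cc2c1
F3 | step 5 | (2R)-5-allyl-2-(2-hydroxypropan-2-yl)-2,3-dihydro-1-benzofuran-7-ol | C=CCc1cc(O)c2O[C@@H](C(C)(C)O)Cc2c1
F4 | step 5 | (2R)-5-allyl-4-bromo-2-(2-hydroxypropan-2-yl)-2,3-dihydro-1-benzofuran-7-ol | C=CCc1cc(O)c2O[C@@H](C(C)(C)O)Cc2c1Br
F5 | step 5 | (2R)-5-allyl-2-(2-hydroxypropan-2-yl)-4-(3-methylbut-2-en-1-yl)-2,3-dihydro-1-benzofuran-7-ol | C=CCc1cc(O)c2O[C@@H](C(C)(C)O)Cc2c1CC=C(C)C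
F6 | step 5 | 9-{3-[(2R)-7-hydroxy-2-(2-hydroxypropan-2-yl)-4-(3-methylbut-2-en-1-yl)-2,3-dihydro-1-benzofuran-5-yl]propyl}-9-borabicyclo[3.3.1]nonane | C(CCc1cc(O)c2O[C@@H](C(C)(C)O)Cc2c1CC=C(C)C)B1C2CCCC1CCC2
F7 | step 5 | 4-{3-[(2R)-7-hydroxy-2-(2-hydroxypropan-2-yl)-4-(3-methylbut-2-en-1-yl)-2,3-dihydro-1-benzofuran-5-yl]propyl}-6-(2-methylbut-3-en-2-yl)-1,3-phenylene bis(2,2-dimethylpropanoate) | C=CC(C)(C)c1cc(CCCc2cc(O)c3O[C@@H](C(C)(C)O)Cc3c2CC=C(C)C)c(OC(=O)C(C)(C)C)cc1OC(=O)C(C)(C)C
F8 | step 8 | 3-[(3-methylbut-2-en-1-yl)oxy]phenyl 2,2-dimethylpropanoate | CC(C)=CCOc1cccc(OC(=O)C(C)(C)C)c1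
F9 | step 8 | 3-hydroxy-4-(2-methylbut-3-en-2-yl)phenyl 2,2-dimethylpropanoate | C=CC(C)(C)c1ccc(OC(=O)C(C)(C)C)cc1O
F10 | step 8 | 5-hydroxy-2-iodo-4-(2-methylbut-3-en-2-yl)phenyl 2,2-dimethylpropanoate | C=CC(C)(C)c1cc(I)c(OC(=O)C(C)(C)C)cc1O
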